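Before I opened an earlier run of this flask, I reckoned by hand what it should hold at the end.

Sub 0.070 M; Rgt2 0.0770 M; time 40 s

* amount of Prd2 at 40 s, in percent of the Sub charged
* concentration of Sub2 in solution at 40 s, in percent of saturation

    Sub ⇌ Sub2, rate k1*(cs1 - [Sub2]) while solid is left; crystals form when [Sub2] > cs1 (cs1 = 24 mM, k1 = 0.0305 /s)
    2 Sub2 → Ofp (k2 = 3.10 /M/s)
    Rgt2 ⇌ Rgt, rate k3*(cs3 - [Rgt]) while solid is left; crystals form when [Rgt] > cs3 (cs3 = 24 mM, k3 = 0.132 /s)
    2 Rgt → Prd (k4 = 0.857 /M/s)
    Sub2 + Rgt → Prd2 (k5 = 0.798 /M/s)

Two solids feed the solution and each dissolved species is lost in pairs, so I looked for the levels at which feed and loss balance (a quasi-steady state). I took both solids to last the run; for Sub, even a solution kept empty draws 41.8 % of the charge by then, less than the whole. Balancing the dissolution of Rgt2 against the pairing of Rgt, and setting its step with Sub2 aside, I got a level of Rgt, R = 19.2 mM. The root of the matching quadratic for Sub2 is S = 7.78 mM, the level of dissolved Sub2 at which its dissolution equals its pairing plus its reaction with Rgt at R. That is 32.4 % of saturation. Prd2 then forms at 0.119 mM/s. The two levels arrive late by about the sum of their relaxation times, the inverse slopes of the balances, which is 11.9 s. So I committed to 4.78 % of the Sub charged.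

The forecast gave 5.4 %, more than my figure, and 32.5 %, and it put the low level down to “its fast second-order loss”.

The flask gave 4.94 % of Prd2, with Sub2 at 32.4 % of saturation.

Sub2 already stood at 30.0 % of saturation at 20.0 s. S also gives the pace of the solid in this flask: dissolution at that level runs at 0.495 mM/s, which by my reckoning leaves 71.7 % of the Sub by 40.0 s, where the flask held 68.9 %.

For the same flask left until 2.5 min, the pace at S spends the charge of Sub in 142 s, a shorter time than its run. The computed flask held Sub at 0 % and Prd2 at 18.3 %.

(Its constants were chosen freely.)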